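**Retrosynthetic overview**
1. Target 9 ⇐ 8 (phenolic acetate removed) ⇐ 7 (anti-elimination of the C4 tertiary alcohol to the C3=C4 alkene).
2. 7 ⇐ 6: the C1–C5 bond is cut. The five- and seven-membered rings form together when the C1=C10 alkene of a ten-membered germacrene opens its (4S,5S)-4,5-epoxide across the ring, as germacrene epoxides are thought to become guaianes.
3. 6 ⇐ 4 + 5 (ester bond); 4 ⇐ 3 by catalyst-controlled epoxidation, which brings in the absolute configuration.
4. 3 ⇐ 1: germacrone supplies the ten-membered ring, all fifteen carbons and the C8 oxygen; its reduction sets the C7/C8 relative configuration.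
5. Ring order: the ten-membered ring is bought; one step then forms the five- and seven-membered rings at once.

Assumption: germacrone (bulk isolate of Geranium macrorrhizum and Curcuma oils) and 4-acetoxy-3-methoxybenzoic acid are taken as inexpensive catalogue chemicals; positions follow germacrane/guaiane numbering (C7 isopropyl, C8 oxygen, C14 on C10, C15 on C4).

**Step 1**
Reactants: 1 germacrone
Product: 3 (±)-trans-germacra-1(10)E,4E-dien-8-ol, via 7,11-dihydrogermacrone 2 (not isolated)
Conditions: Li (6 equiv), NH3(l)/THF, EtOH (4 equiv), −78 → −33 °C; then NH4Cl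
Reagents that add atoms: none
Why: Dissolving-metal (Birch-type) reduction: two electrons and EtOH turn the conjugated enone into ketone 2 through its lithium enolate, and further electron transfer reduces the ketone under thermodynamic control to the more stable alcohol with OH and isopropyl trans (7R*,8S*), as 2-alkylcycloalkanones give trans-2-alkylcycloalkanols; the isolated trisubstituted alkenes are inert, and the product is racemic because germacrone is achiral.

**Step 2**
Reactants: 3 (±)-trans-germacra-1(10)E,4E-dien-8-ol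
Product: 4 (1(10)E,4S,5S,7R,8S)-4,5-epoxygermacr-1(10)-en-8-ol
Conditions: ent-Shi ketone (L-fructose-derived, 30 mol%), KHSO5 (as Oxone, 1.1 equiv), K2CO3, Bu4NHSO4 (5 mol%), MeCN/dimethoxymethane/aq. Na2B4O7–Na2EDTA buffer (pH 10.5), 0 °C; chromatography on Et3N-deactivated silica
Reagents that add atoms: potassium peroxymonosulfate KHSO5 (Oxone), [K+].[O-]S(=O)(=O)OO
Why: Shi asymmetric epoxidation run as a divergent reaction on the racemate: the chiral dioxirane attacks the C4=C5 alkene (C1=C10 is inductively deactivated by the homoallylic C8–O) and, because the two alkene faces exchange by fast ring flipping, imposes the (4S,5S) epoxide on both enantiomers of 3, so the (7R,8S) half gives 4 and the (7S,8R) half gives a diastereomer removed on silica; the enantiomer of 4 could form only against the catalyst preference, which keeps its ee high (theoretical yield 50%).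

**Step 3**
Reactants: 4 (1(10)E,4S,5S,7R,8S)-4,5-epoxygermacr-1(10)-en-8-ol; 5 4-acetoxy-3-methoxybenzoic acid
Product: 6 (1(10)E,4S,5S,7R,8S)-4,5-epoxygermacr-1(10)-en-8-yl 4-acetoxy-3-methoxybenzoate
Conditions: DCC (1.5 equiv), DMAP (0.3 equiv), CH2Cl2, 0 °C → rt
Reagents that add atoms: none
Why: Steglich esterification acylates the C8 hydroxyl with retention under neutral conditions that spare the epoxide and the aryl acetate (which would not survive the pH 10.5 oxidation of step 2), and it removes the free OH that could otherwise open the epoxide to a tetrahydrofuran under acid.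

**Step 4**
Reactants: 6 (1(10)E,4S,5S,7R,8S)-4,5-epoxygermacr-1(10)-en-8-yl 4-acetoxy-3-methoxybenzoate
Product: 8 (5R,7R,8S)-guaia-1(10),3-dien-8-yl 4-acetoxy-3-methoxybenzoate, via 4-hydroxyguai-1(10)-en-8-yl ester 7 (not isolated)
Conditions: (+)-camphor-10-sulfonic acid (anhydrous, 10 mol%), CH2Cl2, 0 °C → rt; then Martin sulfurane Ph2S[OC(CF3)2Ph]2 (1.5 equiv), 0 °C
Reagents that add atoms: none
Why: Biomimetic transannular epoxide–olefin (cation–olefin) cyclization followed in the same flask by Martin sulfurane dehydration: the protonated epoxide is opened at C5 by C1 of the C1=C10 alkene from inside the ring with inversion (this sets C5, H5 cis to the isopropyl group; 5S in 7 and 5R in 8 only through a change in CIP ranking), the tertiary C10 cation loses H1 to the tetrasubstituted 1(10)-alkene (the parthenolide → micheliolide pattern), and the C4 alkoxysulfonium then eliminates anti-periplanar with a ring H3 because H5 is syn to the C4–O bond, giving the 3,4-alkene and not the conjugated 1(10),4-diene.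

**Step 5**
Reactants: 8 (5R,7R,8S)-guaia-1(10),3-dien-8-yl 4-acetoxy-3-methoxybenzoate
Product: 9 (5R,7R,8S)-guaia-1(10),3-dien-8-yl 4-hydroxy-3-methoxybenzoate (CNP0156298.2)
Conditions: pyrrolidine (3 equiv), CH2Cl2, 0 °C, 30 min; sat. NH4Cl wash
Reagents that add atoms: none
Why: Chemoselective aminolysis of the aryl acetate: the phenolic ester is far more electrophilic than the hindered secondary alkyl benzoate, so the phenol is freed without acid or strong base, leaving the skipped 1(10),3-diene and all three stereocenters untouched.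

**Compound list**
1 | germacrone, (3E,7E)-3,7-dimethyl-10-(propan-2-ylidene)cyclodeca-3,7-dien-1-one | O=C1C/C(C)=C/CC/C(C)=C/CC1=C(C)C | starting material
2 | (±)-7,11-dihydrogermacrone, (3E,7E)-3,7-dimethyl-10-(propan-2-yl)cyclodeca-3,7-dien-1-one, racemic at C7 | O=C1C/C(C)=C/CC/C(C)=C/CC1C(C)C | intermediate
3 | (±)-trans-germacra-1(10)E,4E-dien-8-ol, rac-(1S,3E,7E,10R)-3,7-dimethyl-10-(propan-2-yl)cyclodeca-3,7-dien-1-ol; racemate, SMILES shows the (7R,8S) enantiomer that is carried on | O[C@H]1C/C(C)=C/CC/C(C)=C/C[C@@H]1C(C)C | intermediate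
4 | (1(10)E,4S,5S,7R,8S)-4,5-epoxygermacr-1(10)-en-8-ol (trans-epoxide across C4–C5, E alkene C1=C10, OH at C8 trans to isopropyl at C7) | O[C@H]1C/C(C)=C/CC[C@]2(C)O[C@H]2C[C@@H]1C(C)C | intermediate
5 | 4-acetoxy-3-methoxybenzoic acid (O-acetylvanillic acid) | COc1cc(C(=O)O)ccc1OC(C)=O | starting material
6 | (1(10)E,4S,5S,7R,8S)-4,5-epoxygermacr-1(10)-en-8-yl 4-acetoxy-3-methoxybenzoate | COc1cc(C(=O)O[C@H]2C/C(C)=C/CC[C@]3(C)O[C@H]3C[C@@H]2C(C)C)ccc1OC(C)=O | intermediate
7 | (4S,5S,7R,8S)-4-hydroxyguai-1(10)-en-8-yl 4-acetoxy-3-methoxybenzoate (4-OH cis to H5) | COc1cc(C(=O)O[C@H]2CC(C)=C3CC[C@](C)(O)[C@H]3C[C@@H]2C(C)C)ccc1OC(C)=O | intermediate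
8 | (5R,7R,8S)-guaia-1(10),3-dien-8-yl 4-acetoxy-3-methoxybenzoate | COc1cc(C(=O)O[C@H]2CC(C)=C3CC=C(C)[C@H]3C[C@@H]2C(C)C)ccc1OC(C)=O | intermediate
9 | (5R,7R,8S)-guaia-1(10),3-dien-8-yl vanillate, (3aR,5R,6S)-3,8-dimethyl-5-(propan-2-yl)-1,3a,4,5,6,7-hexahydroazulen-6-yl 4-hydroxy-3-methoxybenzoate | COc1cc(C(=O)O[C@H]2CC(C)=C3CC=C(C)[C@H]3C[C@@H]2C(C)C)ccc1O | target

**Totals**
Total steps: 5. Longest linear sequence: 5 (1 → 3 → 4 → 6 → 8 → 9); acid 5 is bought.

**Steps most likely to fail**

Step 2 (epoxidation). The C4=C5 versus C1=C10 selectivity on a homoallylic alcohol may be modest. In addition, the (7R,8S) half may be the mismatched partner for the (4S,5S) face, judged by analogy with germacrene conformer populations.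

Step 4 (cyclization/dehydration). The C10 cation may lose H9 or H14, and the C4 elimination may give the exocyclic 4(15)-alkene or, if it turns cationic, the conjugated 1(10),4-diene. The fallback takes away the alkene that makes the conjugated diene possible. It sets out from 6: the reaction is stopped after the acid stage and 7 is isolated. mCPBA/NaHCO3 (CH2Cl2, 0 °C) epoxidizes the tetrasubstituted C1=C10 alkene to (4S,5R,7R,8S)-1,10-epoxy-4-hydroxyguaian-8-yl 4-acetoxy-3-methoxybenzoate F1 (either epoxide face serves). Martin sulfurane then gives (5R,7R,8S)-1,10-epoxyguai-3-en-8-yl 4-acetoxy-3-methoxybenzoate F2, as in the micheliolide-to-arglabin dehydration. Deoxygenation with PPh3 and CH3ReO3 (5 mol%) in benzene at rt restores the alkene and returns to the route at 8.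

Step 1 (reduction). The trans/cis ratio at C7/C8 under dissolving-metal conditions in a ten-membered ring is argued by analogy, and a base-induced shift of the C1=C10 alkene followed by over-reduction is possible.

**Further compounds**
F1 | step 4 | (4S,5R,7R,8S)-1,10-epoxy-4-hydroxyguaian-8-yl 4-acetoxy-3-methoxybenzoate, epoxide face not fixed | COc1cc(C(=O)O[C@H]2CC4(C)OC43CC[C@](C)(O)[C@H]3C[C@@H]2C(C)C)ccc1OC(C)=O
F2 | step 4 | (5R,7R,8S)-1,10-epoxyguai-3-en-8-yl 4-acetoxy-3-methoxybenzoate, epoxide face not fixed | COc1cc(C(=O)O[C@H]2CC4(C)OC43CC=C(C)[C@H]3C[C@@H]2C(C)C)ccc1OC(C)=O
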